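## The problem

The target 29 is a guaiane: a cyclopentane (C1–C5) trans-fused through C1 and C5 (1αH, 5βH) to a cycloheptane (C1, C5–C10), so a 5–7 bicycle with a defined trans fusion has to be made. Seven stereocentres are present: C1 and C5 at the fusion, the epoxide carbons C3 and C4 (3α,4α-epoxide, 4β-methyl), C7 (β-isopropyl), C8 (β-acyloxy) and the tertiary carbinol C10 (α-OH, β-CH3). C7 can come from the chiral pool and, being next to C8 and 1,4 to C10 across the ring, can bias both. C10 can dictate C1 if both are formed in one stereospecific event; C5 has no neighbour that controls it and is best set by relay from a temporary centre at C3; the 10α-hydroxyl lies on the face where the epoxide must sit and can direct it. The sensitive groups are the trisubstituted epoxide (acid, transannular attack by the C10 hydroxyl), the tertiary alcohol (dehydration), the free phenol (oxidants, bases, acylating agents) and the aryl ester (a UV chromophore), so these should appear late. The enabling feature is the C10(CH3)(OH) centre bonded to the C1–H fusion carbon, together with the methyl-bearing C4 in the five-membered ring. This is the pattern left when a 4-methyl cross-conjugated cyclohexadienone with a quaternary C10 rearranges photochemically in aqueous acid, C1 bonding to C5 and C10 leaving C5 for water. The eudesmane needed for that has a ring B that carries C7 and the C8 oxygen, which are the six ring carbons of carvone with one extra oxygen at the γ-position of its enone.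

## Retrosynthesis

**Phenol and epoxide last (29 ⇒ 28 ⇒ 27).** The O–Si bond of the phenol and the two C–O bonds of the epoxide are cut first. The epoxide is the most acid-sensitive group and the free phenol would not survive a peroxide oxidant, so the order is epoxidation of the silyl-protected ester 27, then desilylation of 28. Compound 27 has two stereocentres fewer than 29. The forward reaction must deliver oxygen to the α face of C3=C4; the 10α-hydroxyl (bishomoallylic) and the shielding 10β-methyl both favour that face.

**Ester bond (27 ⇒ 22 + 25).** The C8–O acyl bond is cut to the diol 22 and the silyl-protected acid 25, which comes in one step from isovanillic acid 23. Carrying the aryl ester from an early stage would save two steps, but it would put a second chromophore into the photochemical step; a late acylation keeps the arene out of it. The forward reaction only has to distinguish the secondary C8 hydroxyl from the tertiary C10 hydroxyl.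

**C5–H and the 3-ene (22 ⇐ 21 ⇐ 18 ⇐ 17).** The C3=C4 alkene with 5βH is traced to the enone 17 (C3=O, C4=C5) by a reductive 1,3-transposition. Hydrogenating the enone would give poor control at C5 and would still require a regiodefined alkene afterwards. The transposition instead passes configuration from C3 to C5: the 3α-alcohol 18 (reagent-controlled reduction) is displaced with inversion by a sulfonylhydrazide, and the resulting diazene hands its hydrogen to the β face of C5, giving 21. The acetate is then removed (22).

**Key disconnection (17 ⇒ 16).** In the retrosynthetic sense C1–C5 is broken, C5–C10 is re-formed and water is removed from C10, which turns the hydroxy-guaienone 17 into the eudesma-1,4-dien-3-one 16. Against cuts that close the seven-membered ring by C–C bond formation, this one creates the cyclopentenone, the cycloheptane, C1 and C10 in a single operation, and it starts from a decalin that is far easier to assemble. Compound 16 has only three stereocentres (C7, C8, C10) and a flat ring A. The forward reaction must open the cyclopropane intermediate toward the 5–7 skeleton and capture C10 with water; the 4-methyl group and the aqueous acetic acid medium are there for that. The C8 oxygen is carried as an acetate, which does not absorb and survives acid.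

**Ring A (16 ⇐ 15 ⇐ 14 ⇐ 10 + 11).** The C1=C2 bond is removed (dehydrogenation of 15), the C4=C5 bond is cut by a retro-aldol (diketone 14) and the C1–C10 bond by a retro-Michael, leading to the cyclohexanone 10 and ethyl vinyl ketone 11. This Robinson-type sequence brings in C1–C4 and the C4 methyl in one reagent. Its one demand is the configuration of the quaternary C10 (methyl cis to isopropyl), which plain base-mediated annulation of 2-methyl-5-alkylcyclohexanones tends to give the wrong way. A chiral-imine Michael addition is therefore used, with the auxiliary and the pseudoaxial acetoxy group both steering the electrophile to the same face.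

**Ring B from carvone (10 ⇐ 8 ⇐ 7 ⇐ 3 ⇐ 2 ⇐ 1).** The C8 oxygen sits on the carbon that is the γ-position of the carvone enone. It is introduced by [4+2] addition of singlet oxygen to the through-conjugated silyl dienol ether 3 of carvotanacetone 2 (from (R)-carvone 1 by selective hydrogenation), which gives the trans-hydroxy enone 7. Mitsunobu inversion with acetic acid gives the cis-acetate 8, and conjugate reduction gives 10. The C5 stereocentre of carvone becomes C7 of the target unchanged. Saturating the isopropenyl group first removes a competing ene site and a doubly allylic hydrogen that would invite aromatisation.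

## Roads not taken

**Alternative 1:** The cut is C8–C9 of the seven-membered ring. In the forward step TiCl4 activates an acid chloride at C8, the methylene terminus of a 2-substituted allylsilane on C1 attacks it, and silicon is lost, giving the dione A1 with a C8 ketone and an exocyclic methylene at C10. Its merits are real: the ring closure is a thermal Lewis-acid step that needs no photochemical equipment, silicon fixes the regiochemistry, and the C8 configuration could be set late by ketone reduction instead of an early Mitsunobu inversion. The weak points for this target are the entropically demanding seven-membered closure, the easy migration of the β,γ-alkene into conjugation with the C8 ketone, and an epimerisable C7 next to that ketone. A1 also lacks the C4 methyl, so a methyl addition, a regioselective dehydration toward C3, the differentiation of two ketones and a face-selective Markovnikov hydration at C10 all remain. In scalability of the ring-closing step this road is better; the chosen plan sets against it that C1 and C10 come from one stereospecific event in step 9 and that all fifteen skeletal carbons are in place from 15 onward.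

**Alternative 2:** The cuts are C1–C5 and C8–C9. Et3N and LiClO4 convert a chloromethyl ketone into an oxyallyl cation that adds across a tethered silyloxydiene in an intramolecular (4+3) cycloaddition, closing both rings at once to give A2. In ring-forming economy this is the strongest of the four ideas: two C–C bonds and both rings arise from an acyclic chain, and the C10 ketone needs only a methyl nucleophile to become the carbinol. Its difficulty is stereochemical. The trans fusion and its relation to the three tether stereocentres depend on tether conformation and on the mode of approach, so several diastereomers are possible. A2 also carries its C8 oxygen α (inversion needed), C7 still has to be set by face-selective reduction of the C6=C7 alkene, the methyl addition at C10 must be face-selective, and the C3 oxygen must be turned into the epoxide by elimination and re-oxidation. The chosen plan is less convergent, but each of its stereocentres comes from the chiral pool, from a stereospecific rearrangement or transposition, or from a reagent-controlled step with close precedent.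

**Alternative 3:** The cut is a one-carbon insertion: C1 is placed between C10 and C5 by Simmons–Smith cyclopropanation (Et2Zn, CH2I2) of a six-membered silyl enol ether, FeCl3-induced cleavage of the inner cyclopropane bond and loss of HCl, which gives the cycloheptenone A3. The sequence is robust and scalable and is the most reliable key step of all four. It delivers only the monocyclic seven-membered ring, however. The cyclopentane with its methyl, the C10 substituents and the stereocentres C1, C5 and C10 would all have to be added to a flexible cycloheptenone with little guidance from the remote C7 and C8. A3 as formulated also has its silyloxy group trans to isopropyl, so C8 would need inversion, and the enantiopure six-membered enone is less accessible than carvone. The chosen plan accepts a photochemical step in exchange for a key step that finishes the whole bicycle and two stereocentres at once.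

Key step: step 9

Assumption: α/β descriptors follow the usual eudesmane and guaiane drawings, monocyclic intermediates keep the carvone locants (C1 carbonyl, C2 methyl, C5 isopropyl), and the target is read as 7β-isopropyl, 8β-acyloxy, 10α-hydroxy, 1αH, 5βH with a 3α,4α-epoxide.

## Route

Step 1
Reactants: 1 (R)-(−)-carvone
Product: 2 (5R)-2-methyl-5-(propan-2-yl)cyclohex-2-en-1-one (carvotanacetone)
Conditions: H2 (1 atm), RhCl(PPh3)3 (cat.), toluene, rt
Reagents that add atoms: none
Why: Homogeneous hydrogenation with RhCl(PPh3)3 reduces the unhindered 1,1-disubstituted isopropenyl alkene much faster than the trisubstituted conjugated C2=C3 bond, so the enone survives; the C5 stereocentre is not touched.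

Step 2
Reactants: 2 (5R)-2-methyl-5-(propan-2-yl)cyclohex-2-en-1-one
Product: 3 trimethyl{[(5R)-2-methyl-5-(propan-2-yl)cyclohexa-1,3-dien-1-yl]oxy}silane
Conditions: MeMgBr, FeCl3 (cat.), Et2O, −20 °C; then Me3SiCl, Et3N, DMPU, −20 °C → rt
Reagents that add atoms: chlorotrimethylsilane, C[Si](C)(C)Cl
Why: Iron-catalysed MeMgBr acts as a base instead of a nucleophile and removes a γ-hydrogen (C4) of the enone; O-silylation of the through-conjugated dienolate gives the 1-silyloxy-1,3-diene (regioselective dienolate formation and trapping), and C5 keeps its configuration because it is neither deprotonated nor part of the diene.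

Step 3
Reactants: 3 trimethyl{[(5R)-2-methyl-5-(propan-2-yl)cyclohexa-1,3-dien-1-yl]oxy}silane
Product: 7 (4R,5R)-4-hydroxy-2-methyl-5-(propan-2-yl)cyclohex-2-en-1-one, via silyloxy endoperoxide 4 (not isolated), via silylperoxy enone 5 (not isolated), via silyloxy enone 6 (not isolated)
Conditions: O2, hν (visible), 5,10,15,20-tetraphenylporphyrin (cat.), CH2Cl2, −78 °C; PPh3, −78 °C → rt; then 1 M HCl, THF, 0 °C
Reagents that add atoms: dioxygen, O=O
Why: Singlet oxygen adds to the cisoid diene termini C1 and C4 in a [4+2] cycloaddition, expected mainly on the face opposite the C5 isopropyl group; the 1-silyloxy endoperoxide collapses by silyl migration to the γ-silylperoxy enone, PPh3 deoxygenates the peroxide and dilute acid removes the silyl group, so the new C4–O bond is trans to isopropyl (4R).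

Step 4
Reactants: 7 (4R,5R)-4-hydroxy-2-methyl-5-(propan-2-yl)cyclohex-2-en-1-one
Product: 8 (4S,5R)-4-acetoxy-2-methyl-5-(propan-2-yl)cyclohex-2-en-1-one
Conditions: AcOH, PPh3, DIAD, THF, 0 °C → rt
Reagents that add atoms: acetic acid, CC(=O)O
Why: Mitsunobu esterification displaces the oxyphosphonium group of the allylic alcohol by acetate in an SN2 reaction with inversion at C4, which places the acetoxy group cis to isopropyl (4S); the allylic position favours substitution over elimination.

Step 5
Reactants: 8 (4S,5R)-4-acetoxy-2-methyl-5-(propan-2-yl)cyclohex-2-en-1-one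
Product: 10 (4R,5R)-4-acetoxy-2-methyl-5-(propan-2-yl)cyclohexan-1-one (mixture of C2 epimers), via silyl enol ether 9 (not isolated)
Conditions: [(Ph3P)CuH]6 (cat.), PhMe2SiH, toluene, rt; then 1 M HCl, THF, 0 °C
Reagents that add atoms: none
Why: Copper hydride-catalysed conjugate reduction (hydride to C3, silyl transfer to oxygen) saturates the enone without touching the allylic acetate, which catalytic hydrogenation could cleave; hydrolysis of the silyl enol ether gives the ketone as a C2 epimer mixture, which does not matter because C2 becomes trigonal in the next step.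

Step 6
Reactants: 10 (4R,5R)-4-acetoxy-2-methyl-5-(propan-2-yl)cyclohexan-1-one; 11 ethyl vinyl ketone (pent-1-en-3-one)
Product: 14 (2R,4R,5R)-4-acetoxy-2-methyl-2-(3-oxopentyl)-5-(propan-2-yl)cyclohexan-1-one, via imine 12 (not isolated), via adduct imine 13 (not isolated)
Conditions: (R)-(+)-1-phenylethylamine (1 equiv), p-TsOH (cat.), toluene, reflux (Dean–Stark); then 11, THF, 40 °C; then 10% aq AcOH, rt
Reagents that add atoms: water, O
Why: Chiral-imine Michael addition: the more substituted secondary enamine tautomer adds to the enone through a cyclic, aza-ene-like transition state, and the (R)-auxiliary directs attack to the face of C2 anti to the pseudoaxial 4-acetoxy and the 5-isopropyl groups (matched case), so the quaternary centre forms as 2R, which is the 10β-methyl configuration; aqueous acid then hydrolyses the imine and returns the auxiliary.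

Step 7
Reactants: 14 (2R,4R,5R)-4-acetoxy-2-methyl-2-(3-oxopentyl)-5-(propan-2-yl)cyclohexan-1-one
Product: 15 8β-acetoxyeudesm-4-en-3-one (7β-isopropyl; 10β-methyl)
Conditions: p-TsOH·H2O (cat.), toluene, reflux (Dean–Stark)
Reagents that add atoms: none
Why: Acid-catalysed intramolecular aldol condensation (second half of a Robinson annulation): the enol of the ethyl ketone (C4) adds to the ring carbonyl (C5) and water is lost into conjugation, closing ring A; no stereocentre is formed and the acetate tolerates the non-nucleophilic acid.

Step 8
Reactants: 15 8β-acetoxyeudesm-4-en-3-one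
Product: 16 8β-acetoxyeudesma-1,4-dien-3-one (7β-isopropyl; 10β-methyl)
Conditions: DDQ, 1,4-dioxane, reflux
Reagents that add atoms: none
Why: DDQ dehydrogenation of a 4-en-3-one under neutral conditions goes through the C2 enol and hydride abstraction from C1, which gives the cross-conjugated 1,4-dien-3-one and not the 4,6-dienone formed under strong acid; the reaction is routine for 4-methyl octalones.

Step 9
Reactants: 16 8β-acetoxyeudesma-1,4-dien-3-one
Product: 17 8β-acetoxy-10α-hydroxy-1αH-guai-4-en-3-one (7β-isopropyl; 10β-methyl)
Conditions: hν (300 nm lamps, Pyrex), AcOH/H2O (1:1), 15 °C, N2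
Reagents that add atoms: water, O
Why: Excitation (n→π*) and intersystem crossing give the triplet dienone, whose β-carbons C1 and C5 bond to form a bicyclo[3.1.0]hexanone oxyallyl zwitterion containing the cyclopropane C1–C5–C10. Protonation on oxygen in acetic acid gives a hydroxyallyl cation; its charge at C4, stabilised by the 4-methyl group, opens the cyclopropane by cleavage of C5–C10, water adds to the emerging tertiary C10 cation and the dienol tautomerises to the cyclopentenone. The closest known reaction type is the rearrangement of santonin-type 4-methyl cross-conjugated cyclohexadienones to 10-oxygenated guai-4-en-3-ones in aqueous acetic acid. The five-membered ring is closed by the photochemical C1–C5 bond across ring A, and the seven-membered ring arises by one-carbon ring expansion when C5–C10 breaks, so that C1 ends between C5 and C10. C1 is controlled by C10: in the tricyclic intermediate ring B is fused to the cyclopropane at C5–C10, so H-1 can only lie on the face opposite the 10β-methyl group and becomes 1αH. C10 is controlled by the breaking bond: water enters anti to the departing C5, with inversion, giving 10α-OH and 10β-CH3. The step needs the 5–7 skeleton in preference to a spiro product, which the 4-methyl group and the unsubstituted C2 secure by localising the charge at C4, and it needs water in preference to acetate capture, which the high water content favours; the C8 acetate and the isopropyl group do not absorb and are remote from the reacting atoms.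

Step 10
Reactants: 17 8β-acetoxy-10α-hydroxy-1αH-guai-4-en-3-one
Product: 18 (3R)-8β-acetoxy-1αH-guai-4-ene-3α,10α-diol
Conditions: (S)-2-methyl-CBS-oxazaborolidine (cat.), BH3·SMe2, THF, −20 °C; then MeOH
Reagents that add atoms: none
Why: Corey–Bakshi–Shibata reduction: the ketone binds the catalyst with its larger alkenyl side (C4) away from the boron substituent, and the (S)-catalyst delivers hydride to the β face to give the (3R)-3α-alcohol under reagent control; the acetate is inert at this temperature and the tertiary hydroxyl only consumes borane.

Step 11
Reactants: 18 (3R)-8β-acetoxy-1αH-guai-4-ene-3α,10α-diol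
Product: 21 8β-acetoxy-1αH,5βH-guai-3-en-10α-ol, via sulfonylhydrazine 19 (not isolated), via allylic diazene 20 (not isolated)
Conditions: 2-nitrobenzenesulfonylhydrazide, PPh3, DEAD, N-methylmorpholine, −30 °C → rt
Reagents that add atoms: none
Why: Reductive 1,3-transposition of an allylic alcohol through a monoalkyl diazene: Mitsunobu displacement by the sulfonylated nitrogen inverts C3 (nitrogen β), loss of 2-nitrobenzenesulfinic acid on warming gives the diazene, and its retro-ene loss of N2 transfers hydrogen to C5 on the same β face while the alkene moves to C3=C4, which sets 5βH and the trans ring fusion; the tertiary alcohol does not enter the Mitsunobu reaction.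

Step 12
Reactants: 21 8β-acetoxy-1αH,5βH-guai-3-en-10α-ol
Product: 22 1αH,5βH-guai-3-ene-8β,10α-diol
Conditions: K2CO3, MeOH, rt
Reagents that add atoms: none
Why: Base-catalysed transesterification removes the secondary acetate; the tertiary alcohol and the trisubstituted alkene are inert to K2CO3 in methanol.

Step 13
Reactants: 23 isovanillic acid (3-hydroxy-4-methoxybenzoic acid)
Product: 25 3-[(tert-butyldimethylsilyl)oxy]-4-methoxybenzoic acid, via bis-silyl derivative 24 (not isolated)
Conditions: TBSCl, imidazole, DMF, rt; then AcOH/THF/H2O (3:1:1), rt
Reagents that add atoms: tert-butyldimethylsilyl chloride, CC(C)(C)[Si](C)(C)Cl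
Why: Both the phenol and the carboxylic acid are silylated, and the much more labile silyl ester is then hydrolysed selectively, which leaves the aryl silyl ether and frees the acid for coupling.

Step 14
Reactants: 22 1αH,5βH-guai-3-ene-8β,10α-diol; 25 3-[(tert-butyldimethylsilyl)oxy]-4-methoxybenzoic acid
Product: 27 8β-{3-[(tert-butyldimethylsilyl)oxy]-4-methoxybenzoyloxy}-1αH,5βH-guai-3-en-10α-ol, via mixed anhydride 26 (not isolated)
Conditions: 2,4,6-trichlorobenzoyl chloride, Et3N, THF, rt; then 22, DMAP, toluene, rt → 60 °C
Reagents that add atoms: none
Why: Yamaguchi esterification: DMAP attacks the mixed anhydride at the less hindered aroyl carbonyl and the acylpyridinium acylates the secondary C8 hydroxyl, while the tertiary C10 hydroxyl is too hindered to react; C8 keeps its configuration because only its O–H bond is broken.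

Step 15
Reactants: 27 8β-{3-[(tert-butyldimethylsilyl)oxy]-4-methoxybenzoyloxy}-1αH,5βH-guai-3-en-10α-ol
Product: 28 3α,4α-epoxy-8β-{3-[(tert-butyldimethylsilyl)oxy]-4-methoxybenzoyloxy}-1αH,5βH-guaian-10α-ol
Conditions: VO(acac)2 (cat.), t-BuOOH, CH2Cl2, 0 °C → rt
Reagents that add atoms: tert-butyl hydroperoxide, CC(C)(C)OO
Why: Hydroxyl-directed epoxidation: the vanadium alkoxide of the 10α-hydroxyl, bishomoallylic to C3=C4, delivers oxygen to the α face, which is also the face not shielded by the 10β-methyl group, and so sets C3 and C4 as the 3α,4α-epoxide with the 4-methyl β; the silyl-protected arene is not oxidised.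

Step 16
Reactants: 28 3α,4α-epoxy-8β-{3-[(tert-butyldimethylsilyl)oxy]-4-methoxybenzoyloxy}-1αH,5βH-guaian-10α-ol
Product: 29 3α,4α-epoxy-8β-(3-hydroxy-4-methoxybenzoyloxy)-1αH,5βH-guaian-10α-ol (the target)
Conditions: Bu4NF, AcOH, THF, 0 °C
Reagents that add atoms: none
Why: Fluoride cleaves the aryl silyl ether rapidly at 0 °C, and buffering with acetic acid keeps the phenoxide from attacking the ester or the epoxide; the tertiary alcohol and the epoxide are untouched.

## Compound list

1 | (R)-(−)-carvone | CC1=CC[C@H](CC1=O)C(C)=C | starting material
2 | (5R)-2-methyl-5-(propan-2-yl)cyclohex-2-en-1-one (carvotanacetone) | CC1=CC[C@H](CC1=O)C(C)C | intermediate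
3 | trimethyl{[(5R)-2-methyl-5-(propan-2-yl)cyclohexa-1,3-dien-1-yl]oxy}silane | CC1=C(O[Si](C)(C)C)C[C@@H](C=C1)C(C)C | intermediate
4 | trimethyl{[6-methyl-8-(propan-2-yl)-2,3-dioxabicyclo[2.2.2]oct-5-en-1-yl]oxy}silane, peroxide bridge on the face opposite isopropyl | CC1=C[C@@H]2OO[C@@]1(O[Si](C)(C)C)C[C@@H]2C(C)C | intermediate
5 | (4R,5R)-2-methyl-5-(propan-2-yl)-4-[(trimethylsilyl)peroxy]cyclohex-2-en-1-one | CC1=C[C@H](OO[Si](C)(C)C)[C@H](CC1=O)C(C)C | intermediate
6 | (4R,5R)-2-methyl-5-(propan-2-yl)-4-[(trimethylsilyl)oxy]cyclohex-2-en-1-one | CC1=C[C@H](O[Si](C)(C)C)[C@H](CC1=O)C(C)C | intermediate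
7 | (4R,5R)-4-hydroxy-2-methyl-5-(propan-2-yl)cyclohex-2-en-1-one (hydroxyl trans to isopropyl) | CC1=C[C@H](O)[C@H](CC1=O)C(C)C | intermediate
8 | (4S,5R)-4-acetoxy-2-methyl-5-(propan-2-yl)cyclohex-2-en-1-one (acetoxy cis to isopropyl) | CC1=C[C@@H](OC(C)=O)[C@H](CC1=O)C(C)C | intermediate
9 | (4R,5R)-4-acetoxy-1-[dimethyl(phenyl)silyloxy]-2-methyl-5-(propan-2-yl)cyclohex-1-ene | CC1=C(O[Si](C)(C)c2ccccc2)C[C@@H]([C@@H](C1)OC(C)=O)C(C)C | intermediate
10 | (4R,5R)-4-acetoxy-2-methyl-5-(propan-2-yl)cyclohexan-1-one, C2 epimer mixture | CC1C[C@@H](OC(C)=O)[C@H](CC1=O)C(C)C | intermediate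
11 | ethyl vinyl ketone (pent-1-en-3-one) | CCC(=O)C=C | starting material
12 | N-[(1R)-1-phenylethyl] imine of 10 | CC1C[C@@H](OC(C)=O)[C@H](CC1=N[C@H](C)c2ccccc2)C(C)C | intermediate
13 | N-[(1R)-1-phenylethyl] imine of (2R,4R,5R)-4-acetoxy-2-methyl-2-(3-oxopentyl)-5-(propan-2-yl)cyclohexan-1-one | CCC(=O)CC[C@]1(C)C[C@@H](OC(C)=O)[C@H](CC1=N[C@H](C)c2ccccc2)C(C)C | intermediate
14 | (2R,4R,5R)-4-acetoxy-2-methyl-2-(3-oxopentyl)-5-(propan-2-yl)cyclohexan-1-one | CCC(=O)CC[C@]1(C)C[C@@H](OC(C)=O)[C@H](CC1=O)C(C)C | intermediate
15 | 8β-acetoxyeudesm-4-en-3-one (7β-isopropyl; 10β-methyl) | CC(=O)O[C@@H]1C[C@@]2(C)CCC(=O)C(C)=C2C[C@@H]1C(C)C | intermediate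
16 | 8β-acetoxyeudesma-1,4-dien-3-one (7β-isopropyl; 10β-methyl) | CC(=O)O[C@@H]1C[C@@]2(C)C=CC(=O)C(C)=C2C[C@@H]1C(C)C | intermediate
17 | 8β-acetoxy-10α-hydroxy-1αH-guai-4-en-3-one | CC(=O)O[C@@H]1C[C@@](C)(O)[C@@H]2CC(=O)C(C)=C2C[C@@H]1C(C)C | intermediate
18 | (3R)-8β-acetoxy-1αH-guai-4-ene-3α,10α-diol | CC(=O)O[C@@H]1C[C@@](C)(O)[C@@H]2C[C@@H](O)C(C)=C2C[C@@H]1C(C)C | intermediate
19 | N-(8β-acetoxy-10α-hydroxy-1αH-guai-4-en-3β-yl)-2-nitrobenzenesulfonohydrazide (C3 on the sulfonylated nitrogen) | CC(=O)O[C@@H]1C[C@@](C)(O)[C@@H]2C[C@H](N(N)S(=O)(=O)c3ccccc3[N+](=O)[O-])C(C)=C2C[C@@H]1C(C)C | intermediate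
20 | 8β-acetoxy-3β-diazenyl-1αH-guai-4-en-10α-ol | CC(=O)O[C@@H]1C[C@@](C)(O)[C@@H]2C[C@H](N=N)C(C)=C2C[C@@H]1C(C)C | intermediate
21 | 8β-acetoxy-1αH,5βH-guai-3-en-10α-ol | CC(=O)O[C@@H]1C[C@@](C)(O)[C@@H]2CC=C(C)[C@H]2C[C@@H]1C(C)C | intermediate
22 | 1αH,5βH-guai-3-ene-8β,10α-diol | O[C@@H]1C[C@@](C)(O)[C@@H]2CC=C(C)[C@H]2C[C@@H]1C(C)C | intermediate
23 | isovanillic acid (3-hydroxy-4-methoxybenzoic acid) | COc1ccc(C(=O)O)cc1O | starting material
24 | tert-butyldimethylsilyl 3-[(tert-butyldimethylsilyl)oxy]-4-methoxybenzoate | COc1ccc(C(=O)O[Si](C)(C)C(C)(C)C)cc1O[Si](C)(C)C(C)(C)C | intermediate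
25 | 3-[(tert-butyldimethylsilyl)oxy]-4-methoxybenzoic acid | COc1ccc(C(=O)O)cc1O[Si](C)(C)C(C)(C)C | intermediate
26 | 3-[(tert-butyldimethylsilyl)oxy]-4-methoxybenzoic 2,4,6-trichlorobenzoic anhydride | COc1ccc(C(=O)OC(=O)c2c(Cl)cc(Cl)cc2Cl)cc1O[Si](C)(C)C(C)(C)C | intermediate
27 | 8β-{3-[(tert-butyldimethylsilyl)oxy]-4-methoxybenzoyloxy}-1αH,5βH-guai-3-en-10α-ol | COc1ccc(C(=O)O[C@@H]2C[C@@](C)(O)[C@@H]3CC=C(C)[C@H]3C[C@@H]2C(C)C)cc1O[Si](C)(C)C(C)(C)C | intermediate
28 | 3α,4α-epoxy-8β-{3-[(tert-butyldimethylsilyl)oxy]-4-methoxybenzoyloxy}-1αH,5βH-guaian-10α-ol | COc1ccc(C(=O)O[C@@H]2C[C@@](C)(O)[C@@H]3C[C@H]4O[C@@]4(C)[C@H]3C[C@@H]2C(C)C)cc1O[Si](C)(C)C(C)(C)C | intermediate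
29 | 3α,4α-epoxy-8β-(3-hydroxy-4-methoxybenzoyloxy)-1αH,5βH-guaian-10α-ol (CNP0264062.2) | COc1ccc(C(=O)O[C@@H]2C[C@@](C)(O)[C@@H]3C[C@H]4O[C@@]4(C)[C@H]3C[C@@H]2C(C)C)cc1O | target

## Step count and least certain steps

Total step count: 16. Longest linear sequence: 15 steps (steps 1–12 and 14–16, from 1 to 29); step 13 is a one-step branch from 23.

**Step 9 (key step).** The risks are secondary photoreaction of the product enone on over-irradiation, partial capture of the C10 cation by acetic acid instead of water, and drift of the zwitterion into the lumiketone pathway if protonation is slow. The fallback changes the trapping nucleophile and the protecting-group pattern. It sets out from 16, which is irradiated in anhydrous acetic acid so that C10 is captured as the acetate, giving 8β,10α-diacetoxy-1αH-guai-4-en-3-one F1. This is reduced with the (S)-oxazaborolidine and BH3·SMe2 to 8β,10α-diacetoxy-1αH-guai-4-en-3α-ol F2, and the sulfonylhydrazide transposition then gives 8β,10α-diacetoxy-1αH,5βH-guai-3-ene F3. LiAlH4 in THF at 0 °C cleaves both acetates, and the sequence returns to the route at 22.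

**Step 2.** The base may deprotonate at C6 instead of C4, which would give the cross-conjugated dienol ether, or the Grignard reagent may add to the carbonyl. The fallback replaces directed deprotonation by thermodynamic, acid-catalysed enol acetylation. It sets out from 2, which with isopropenyl acetate and p-TsOH at reflux should give the through-conjugated dienyl acetate (5R)-2-methyl-5-(propan-2-yl)cyclohexa-1,3-dien-1-yl acetate F4. Sensitised photooxygenation of this gives 6-methyl-8-(propan-2-yl)-2,3-dioxabicyclo[2.2.2]oct-5-en-1-yl acetate F5 (peroxide bridge opposite isopropyl), and thiourea in methanol reduces the O–O bond; the acetoxy hemiketal collapses with loss of acetic acid and the sequence returns at 7.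

**Step 4.** Displacement at a carbinol flanked by the isopropyl-bearing carbon may be slow with a weak acid, and the activated alcohol may instead eliminate toward a dienone that tautomerises to a phenol. The fallback sets out from 7 and uses the more acidic 4-nitrobenzoic acid (PPh3, DIAD, toluene) to give (4S,5R)-2-methyl-4-(4-nitrobenzoyloxy)-5-(propan-2-yl)cyclohex-2-en-1-one F6. Methanolysis (K2CO3, MeOH, 0 °C) gives the cis-alcohol (4S,5R)-4-hydroxy-2-methyl-5-(propan-2-yl)cyclohex-2-en-1-one F7, and acetylation (Ac2O, pyridine, DMAP) returns to the route at 8. F7 is also the compound that any syn-face photooxygenation in step 3 would produce, so a facial mixture from step 3 converges on 8 through the same acetylation.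

**Step 6.** The Michael addition of a hindered, tetrasubstituted enamine may be sluggish, the facial selectivity may erode if the reactive conformer differs from the one assumed, and the amine may attack the acetate during imine formation. The fallback replaces auxiliary control by a Lewis-acid Mukaiyama–Michael reaction under substrate control. It sets out from the silyl enol ether 9, isolated from step 5 without hydrolysis, which is treated with 11 and BF3·OEt2 in CH2Cl2 at −78 °C. Attack anti to the pseudoaxial acetoxy group should give 14 directly on work-up, where the route is rejoined; the detour makes no compound outside the list (F0).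

**Step 11.** The activated allylic alcohol may eliminate to a cyclopentadiene or react at the wrong allyl terminus, and the hydrazide reagent may decompose before displacement at the hindered carbinol. The fallback is a palladium-mediated formate reduction, which is likewise stereospecific. It sets out from 18, which is formylated at the secondary hydroxyl (acetic formic anhydride, pyridine, 0 °C) to give 8β-acetoxy-3α-formyloxy-1αH-guai-4-en-10α-ol F8. Pd(OAc)2 and n-Bu3P in dioxane (the palladium diacetate is reduced in the flask to zerovalent palladium) ionise the formate anti, placing the metal on the β face; decarboxylation and hydride transfer from palladium to the more substituted terminus C5 on that face return to the route at 21.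

## Further compounds

F1 | step 9 | 8β,10α-diacetoxy-1αH-guai-4-en-3-one | CC(=O)O[C@@H]1C[C@@](C)(OC(C)=O)[C@@H]2CC(=O)C(C)=C2C[C@@H]1C(C)C
F2 | step 9 | 8β,10α-diacetoxy-1αH-guai-4-en-3α-ol | CC(=O)O[C@@H]1C[C@@](C)(OC(C)=O)[C@@H]2C[C@@H](O)C(C)=C2C[C@@H]1C(C)C
F3 | step 9 | 8β,10α-diacetoxy-1αH,5βH-guai-3-ene | CC(=O)O[C@@H]1C[C@@](C)(OC(C)=O)[C@@H]2CC=C(C)[C@H]2C[C@@H]1C(C)C
F4 | step 2 | (5R)-2-methyl-5-(propan-2-yl)cyclohexa-1,3-dien-1-yl acetate | CC1=C(OC(C)=O)C[C@@H](C=C1)C(C)C
F5 | step 2 | 6-methyl-8-(propan-2-yl)-2,3-dioxabicyclo[2.2.2]oct-5-en-1-yl acetate, peroxide bridge opposite isopropyl | CC1=C[C@@H]2OO[C@@]1(OC(C)=O)C[C@@H]2C(C)C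
F6 | step 4 | (4S,5R)-2-methyl-4-(4-nitrobenzoyloxy)-5-(propan-2-yl)cyclohex-2-en-1-one | CC1=C[C@@H](OC(=O)c2ccc(cc2)[N+](=O)[O-])[C@H](CC1=O)C(C)C
F7 | step 4 | (4S,5R)-4-hydroxy-2-methyl-5-(propan-2-yl)cyclohex-2-en-1-one | CC1=C[C@@H](O)[C@H](CC1=O)C(C)C
F0 | step 6 | none | none
F8 | step 11 | 8β-acetoxy-3α-formyloxy-1αH-guai-4-en-10α-ol | CC(=O)O[C@@H]1C[C@@](C)(O)[C@@H]2C[C@@H](OC=O)C(C)=C2C[C@@H]1C(C)C
A1 | alternative 1 | 15-nor-1αH,5βH-guai-10(14)-ene-4,8-dione (7β-isopropyl) | O=C1CC(=C)[C@@H]2CCC(=O)[C@H]2C[C@@H]1C(C)C
A2 | alternative 2 | 3α-(tert-butyldimethylsilyloxy)-8α-(triethylsilyloxy)-14-nor-1αH,5βH-guai-6-en-10-one (4β-methyl) | O=C1C[C@H](O[Si](CC)(CC)CC)C(C(C)C)=C[C@@H]2[C@@H](C)[C@H](O[Si](C)(C)C(C)(C)C)C[C@@H]12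
A3 | alternative 3 | (5R,6S)-6-(tert-butyldimethylsilyloxy)-5-(propan-2-yl)cyclohept-2-en-1-one (silyloxy trans to isopropyl) | O=C1C=CC[C@H](C(C)C)[C@@H](O[Si](C)(C)C(C)(C)C)C1
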